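**Retrosynthetic overview**

1. Both C–Br bonds (C4, C4′) are cut back to axial alcohols (Appel, inversion), these to a diketone (L-Selectride), and the acetate to the tertiary alcohol.
2. The strategy rests on C1′, the fully substituted acetoxy carbon of the side cyclohexane. Its two ring bonds C1′–C2′ and C1′–C6′ are cut to the ester carbon of the core acetic ester and a 1,5-di-Grignard, whose C4′H(O)–C3′Me2–C2′H2 unit is the CH(OH)–CMe2–CH2O unit of (S)-pantolactone.
3. Core: C4 carbinol from the ketone; C1 by hydrogenation of an exocyclic enoate; γ-lactone C3a–C(=O)–O–C7 by capture of a C7 cation by the C3a carboxamide; cyclopentane bond C1–C7a by Pd-catalysed enyne cycloisomerisation; C3a by auxiliary-controlled Birch reduction–alkylation of 2-methoxy-5-methylbenzoic acid.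
4. Ring order: core cyclohexane (from the arene), cyclopentane, lactone, then the side-ring cyclohexane.

Key step: step 16

Numbering used: core hydrindane C1 (bears the CH2CO2Me arm), C2, C3, C3a (quaternary, bears the lactone C=O), C4 (CHBr), C5, C6, C7 (C(CH3)–O), C7a; side ring C1′ (OAc), C2′, C3′ (CMe2), C4′ (CHBr), C5′, C6′. The target is read as (1R,3aR,4R,7S,7aS,1′R,4′R): cis-fused hydrindane, H-7a and Br-4 on the lactone face, the C1 arm cis to C7, OAc axial and Br equatorial on the side ring.

Assumption: the (R)-configured auxiliary steers the alkylation of step 2 to the face that gives (1S)-7; if the sense of induction proves opposite, the commercial (S)-auxiliary is used and nothing else changes.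

**Core acetic ester (steps 1–9)**

Step 1
Reactants: 1 2-methoxy-5-methylbenzoic acid; 2 (R)-2-(methoxymethyl)pyrrolidine
Product: 4 (R)-1-(2-methoxy-5-methylbenzoyl)-2-(methoxymethyl)pyrrolidine, via acid chloride 3 (not isolated)
Conditions: (COCl)2, cat. DMF, CH2Cl2, 0 °C → rt; then 2, Et3N, CH2Cl2, 0 °C → rt
Reagents that add atoms: none
Why: Acyl chloride formation and amidation attach the prolinol-derived auxiliary; no stereocentre is formed and that of 2 is untouched.

Step 2
Reactants: 4 (R)-1-(2-methoxy-5-methylbenzoyl)-2-(methoxymethyl)pyrrolidine; 5 (4-bromobut-1-yn-1-yl)trimethylsilane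
Product: 7 (R)-1-{[(1S)-2-methoxy-5-methyl-1-[4-(trimethylsilyl)but-3-yn-1-yl]cyclohexa-2,5-dien-1-yl]carbonyl}-2-(methoxymethyl)pyrrolidine, via potassium amide enolate 6 (not isolated)
Conditions: K, NH3(l)/THF, t-BuOH (1 equiv), −78 °C; piperylene; then 5, −78 °C → rt
Reagents that add atoms: none
Why: Schultz-type Birch reduction–alkylation: dissolving-metal reduction gives the chelated amide enolate 6, which should be alkylated at the ipso carbon on the face left open by the methoxymethylpyrrolidine, setting the quaternary C3a while the methoxy- and methyl-bearing carbons stay olefinic.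

Step 3
Reactants: 7 silyl alkyne from step 2
Product: 9 methyl 5-[(1S)-2-methoxy-5-methyl-1-{[(R)-2-(methoxymethyl)pyrrolidin-1-yl]carbonyl}cyclohexa-2,5-dien-1-yl]pent-2-ynoate, via caesium alkynoate 8 (not isolated)
Conditions: CsF, CO2 (1 atm), DMSO, rt; then MeI, rt
Reagents that add atoms: carbon dioxide, O=C=O; iodomethane, CI
Why: Fluoride-mediated desilylative carboxylation of the alkynylsilane followed by O-alkylation of the caesium carboxylate should give the alkynoate without touching the enol ether, the amide or C3a.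

Step 4
Reactants: 9 enol ether alkynoate
Product: 10 methyl 5-[(1S)-3-methyl-1-{[(R)-2-(methoxymethyl)pyrrolidin-1-yl]carbonyl}-6-oxocyclohex-2-en-1-yl]pent-2-ynoate
Conditions: 1 M HCl, THF, 0 °C
Reagents that add atoms: water, O
Why: Acid hydrolysis of the enol ether, which is protonated far more readily than the trisubstituted alkene, unmasks the C4 ketone; C3a is quaternary, so neither epimerisation nor conjugation is possible.

Step 5
Reactants: 10 keto enyne
Product: 11 methyl (E)-[(3aS,7aS)-7-methylene-4-oxo-3a-{[(R)-2-(methoxymethyl)pyrrolidin-1-yl]carbonyl}octahydro-1H-inden-1-ylidene]acetate (cis-fused; H-7a cis to the carboxamide)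
Conditions: Pd(OAc)2 (5 mol %), PPh3 (10 mol %), benzene, 70 °C
Reagents that add atoms: none
Why: Palladium-catalysed Alder-ene cycloisomerisation of a 1,6-enyne (Trost): the three-atom tether can deliver alkyne carbon C1 only to the face of C7a on which it sits, so the new cyclopentane is cis-fused, and β-hydride loss from the methyl group leaves the 1,4-diene; an endocyclic Δ6 isomer would converge in step 6.

Step 6
Reactants: 11 bicyclic dienyl keto amide
Product: 13 methyl (E)-ylideneacetate of the (3aS,7S,7aS)-7-methyl-4-oxohydrindane-3a-carboxylic acid 7-lactone, via iminium ether trifluoroacetate 12 (not isolated)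
Conditions: CF3CO2H, CH2Cl2, 0 °C; then aq. NaHCO3
Reagents that add atoms: water, O
Why: Cationic lactonisation: Markovnikov protonation of the 1,1-disubstituted alkene gives the tertiary C7 cation, which only the carboxamide oxygen on the same face can reach, and hydrolysis of iminium ether 12 gives the γ-lactone and releases the auxiliary; C7 is thereby set with oxygen cis to the carbonyl carbon and methyl on the cyclopentane face.

Step 7
Reactants: 13 tricyclic keto lactone enoate
Product: 14 methyl [(1R,3aS,7S,7aS)-7-methyl-4-oxohydrindan-1-yl]acetate 3a-carboxylic acid 7-lactone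
Conditions: H2 (1 atm), 10% Pd/C, EtOAc, rt
Reagents that add atoms: none
Why: Heterogeneous hydrogenation of the exocyclic enoate should deliver hydrogen to C1 from the face flanked by H-7a and not by the fully substituted C7, which places the acetic ester arm cis to C7 (1R).

Step 8
Reactants: 14 saturated keto lactone ester
Product: 15 methyl [(1R,3aS,4S,7S,7aS)-4-hydroxy-7-methylhydrindan-1-yl]acetate 3a-carboxylic acid 7-lactone (axial alcohol)
Conditions: NaBH4, MeOH, −20 °C
Reagents that add atoms: none
Why: Borohydride reduction is chemoselective for the ketone; the axial trajectory at C4 is blocked by C1, which is axial on C7a and 1,3 to C4, so hydride should enter equatorially and give the axial alcohol (4S).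

Step 9
Reactants: 15 axial alcohol
Product: 16 core acetic ester, methyl [(1R,3aS,4S,7S,7aS)-4-(tert-butyldimethylsilyloxy)-7-methylhydrindan-1-yl]acetate 3a-carboxylic acid 7-lactone
Conditions: TBSOTf, 2,6-lutidine, CH2Cl2, 0 °C → rt
Reagents that add atoms: tert-butyldimethylsilyl trifluoromethanesulfonate, CC(C)(C)[Si](C)(C)OS(=O)(=O)C(F)(F)F
Why: Silylation with a silyl triflate is the standard answer to a hindered axial secondary alcohol; no stereocentre changes.

**Di-Grignard reagent (steps 10–15)**

Step 10
Reactants: 17 (S)-pantolactone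
Product: 18 (S)-3-(tert-butyldimethylsilyloxy)-4,4-dimethyldihydrofuran-2(3H)-one
Conditions: TBSCl, imidazole, DMF, rt
Reagents that add atoms: tert-butyldimethylsilyl chloride, CC(C)(C)[Si](C)(C)Cl
Why: Imidazole-mediated silylation of the secondary alcohol; the stereocentre is untouched.

Step 11
Reactants: 18 silylated pantolactone
Product: 19 (3S)-3-(tert-butyldimethylsilyloxy)-4,4-dimethyltetrahydrofuran-2-ol (anomeric mixture)
Conditions: DIBAL-H, CH2Cl2, −78 °C; Rochelle salt
Reagents that add atoms: none
Why: Half-reduction of a lactone with DIBAL-H at low temperature stops at the aluminium hemiacetal and gives the lactol after work-up.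

Step 12
Reactants: 19 lactol
Product: 20 (R)-3-(tert-butyldimethylsilyloxy)-2,2-dimethylpent-4-en-1-ol
Conditions: Ph3PCH3Br, n-BuLi, THF, 0 °C → rt
Reagents that add atoms: methyltriphenylphosphonium bromide, C[P+](c1ccccc1)(c1ccccc1)c1ccccc1.[Br-]
Why: Wittig methylenation of the open-chain hydroxy aldehyde in equilibrium with the lactol; the lithium ylide is chosen to keep 1,3-silyl migration to the primary alkoxide slow.

Step 13
Reactants: 20 alkenol
Product: 22 (R)-3-(tert-butyldimethylsilyloxy)-2,2-dimethylpentane-1,5-diol, via alkyl-9-BBN adduct 21 (not isolated)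
Conditions: 9-BBN, THF, rt; then NaOH, H2O2, 0 °C
Reagents that add atoms: hydrogen peroxide, OO
Why: Anti-Markovnikov hydroboration of the terminal alkene and oxidation of the C–B bond give the primary alcohol; the stereocentre is untouched.

Step 14
Reactants: 22 diol
Product: 23 (R)-1,5-dibromo-3-(tert-butyldimethylsilyloxy)-2,2-dimethylpentane
Conditions: PPh3, CBr4, toluene, 0 → 70 °C
Reagents that add atoms: carbon tetrabromide, BrC(Br)(Br)Br
Why: Appel bromination: the unhindered primary carbinol reacts in the cold and the neopentyl one on heating, a substitution known to proceed without rearrangement.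

Step 15
Reactants: 23 dibromide
Product: 24 (R)-[3-(tert-butyldimethylsilyloxy)-2,2-dimethylpentane-1,5-diyl]bis(magnesium bromide)
Conditions: Mg turnings (I2-activated), THF, 40 °C
Reagents that add atoms: magnesium, [Mg]
Why: Magnesium insertion into both primary C–Br bonds as for 1,5-dibromopentane; both C–Mg bonds are γ to the silyloxy group, so no β-elimination is possible.

**Key step and endgame (steps 16–21)**

Step 16
Reactants: 16 core acetic ester; 24 1,5-di-Grignard reagent
Product: 26 side-ring tertiary alcohol bis-silyl ether, (1′R,4′R)-1′-[core-C1-methyl]-4′-(tert-butyldimethylsilyloxy)-3′,3′-dimethylcyclohexan-1′-ol with the core of 16 unchanged, via keto-Grignard intermediate 25 (not isolated)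
Conditions: 24 (1.3 equiv) added slowly to 16, THF, −40 → 0 °C; aq. NH4Cl
Reagents that add atoms: none
Why: Double Grignard addition to an ester: the unhindered primary C–Mg terminus adds to the methyl ester, methoxide is lost, and ketone 25 is captured intramolecularly by the neopentyl C–Mg terminus. The closest known reaction is the synthesis of 1-substituted cyclohexanols from esters and pentamethylene-bis(magnesium bromide). The side ring closes 6-exo-trig (C1′–C2′ after C1′–C6′) through a chair. C1′ is controlled by the C4′ silyloxy centre from pantolactone: the OTBS group and the core CH2 arm should sit equatorial and the alkoxide axial, because an axial CH2 arm would be syn-axial to the axial C3′ methyl; the preference of OTBS for the equatorial site next to the gem-dimethyl group is modest, so the C1′ epimer is the expected minor product. The step needs ester-over-lactone selectivity, which rests on the lactone carbonyl being attached to the quaternary C3a and flanked by the axial C4 silyl ether. Slow addition at low temperature keeps the reagent dilute so that ring closure outruns a second intermolecular addition.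

Step 17
Reactants: 26 tertiary alcohol
Product: 27 tertiary acetate bis-silyl ether
Conditions: Ac2O, DMAP, Et3N, CH2Cl2, 40 °C
Reagents that add atoms: acetic anhydride, CC(=O)OC(C)=O
Why: DMAP-catalysed acylation of the tertiary alcohol, the only free hydroxyl group; it is done first so that the later bromination meets no free tertiary carbinol.

Step 18
Reactants: 27 acetate bis-silyl ether
Product: 28 acetate diol (C4 axial OH, C4′ equatorial OH)
Conditions: HF·pyridine, THF, 0 °C → rt
Reagents that add atoms: none
Why: Fluoride cleavage of both silyl ethers under conditions that leave the tertiary acetate and the lactone alone.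

Step 19
Reactants: 28 acetate diol
Product: 29 acetate diketone (C4 and C4′ ketones)
Conditions: Dess–Martin periodinane, NaHCO3, CH2Cl2, rt
Reagents that add atoms: none
Why: Dess–Martin oxidation of both secondary alcohols; neither ketone has a leaving group in the β-position and C3a cannot enolise.

Step 20
Reactants: 29 acetate diketone
Product: 30 acetate diol with both hydroxyl groups axial (4S,4′S)
Conditions: L-Selectride, THF, −78 °C; aq. NH4Cl
Reagents that add atoms: none
Why: L-Selectride reduction: the bulky hydride should attack both ketones along the equatorial trajectory (at C4 the axial face is also blocked by C1), giving the two axial alcohols, as known for 3-oxo-4,4-dimethyl steroids and triterpenoids.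

Step 21
Reactants: 30 bis-axial diol
Product: 31 target CNP0133010.1, (1R,3aR,4R,7S,7aS,1′R,4′R)
Conditions: PPh3, CBr4, toluene, 0 → 60 °C
Reagents that add atoms: carbon tetrabromide, BrC(Br)(Br)Br
Why: Appel bromination with inversion at both carbinol carbons: backside displacement of the axial oxyphosphonium groups by bromide should give the two equatorial bromides (4R, 4′R).

**Compound list**

1 | 2-methoxy-5-methylbenzoic acid | COc1ccc(C)cc1C(=O)O | starting material
2 | (R)-2-(methoxymethyl)pyrrolidine | COC[C@H]1CCCN1 | starting material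
3 | 2-methoxy-5-methylbenzoyl chloride | COc1ccc(C)cc1C(Cl)=O | intermediate
4 | (R)-1-(2-methoxy-5-methylbenzoyl)-2-(methoxymethyl)pyrrolidine | COC[C@H]1CCCN1C(=O)c1cc(C)ccc1OC | intermediate
5 | (4-bromobut-1-yn-1-yl)trimethylsilane | C[Si](C)(C)C#CCCBr | starting material
6 | potassium amide enolate of the 1,4-dihydrobenzamide | COC[C@H]1CCCN1C([O-])=C1C=C(C)CC=C1OC.[K+] | intermediate
7 | (R)-1-{[(1S)-2-methoxy-5-methyl-1-[4-(trimethylsilyl)but-3-yn-1-yl]cyclohexa-2,5-dien-1-yl]carbonyl}-2-(methoxymethyl)pyrrolidine | C[Si](C)(C)C#CCC[C@@]1(C(=O)N2CCC[C@@H]2COC)C(OC)=CCC(C)=C1 | intermediate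
8 | caesium alkynoate of 9 | [Cs+].[O-]C(=O)C#CCC[C@@]1(C(=O)N2CCC[C@@H]2COC)C(OC)=CCC(C)=C1 | intermediate
9 | methyl 5-[(1S)-2-methoxy-5-methyl-1-{[(R)-2-(methoxymethyl)pyrrolidin-1-yl]carbonyl}cyclohexa-2,5-dien-1-yl]pent-2-ynoate | COC(=O)C#CCC[C@@]1(C(=O)N2CCC[C@@H]2COC)C(OC)=CCC(C)=C1 | intermediate
10 | methyl 5-[(1S)-3-methyl-1-{[(R)-2-(methoxymethyl)pyrrolidin-1-yl]carbonyl}-6-oxocyclohex-2-en-1-yl]pent-2-ynoate | COC(=O)C#CCC[C@@]1(C(=O)N2CCC[C@@H]2COC)C(=O)CCC(C)=C1 | intermediate
11 | methyl (E)-[(3aS,7aS)-7-methylene-4-oxo-3a-{[(R)-2-(methoxymethyl)pyrrolidin-1-yl]carbonyl}octahydro-1H-inden-1-ylidene]acetate, cis-fused | COC(=O)/C=C1\CC[C@@]2(C(=O)N3CCC[C@@H]3COC)C(=O)CCC(=C)[C@@H]12 | intermediate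
12 | cyclic iminium ether (C3a–C(=N+)–O–C7) trifluoroacetate | COC(=O)/C=C1\CC[C@@]23C(=[N+]4CCC[C@@H]4COC)O[C@@](C)(CCC2=O)[C@@H]13.[O-]C(=O)C(F)(F)F | intermediate
13 | methyl (E)-ylideneacetate of the (3aS,7S,7aS)-7-methyl-4-oxohydrindane-3a-carboxylic acid 7-lactone | COC(=O)/C=C1\CC[C@@]23C(=O)O[C@@](C)(CCC2=O)[C@@H]13 | intermediate
14 | methyl [(1R,3aS,7S,7aS)-7-methyl-4-oxohydrindan-1-yl]acetate 3a-carboxylic acid 7-lactone | COC(=O)C[C@H]1CC[C@@]23C(=O)O[C@@](C)(CCC2=O)[C@@H]13 | intermediate
15 | methyl [(1R,3aS,4S,7S,7aS)-4-hydroxy-7-methylhydrindan-1-yl]acetate 3a-carboxylic acid 7-lactone, axial OH | COC(=O)C[C@H]1CC[C@@]23C(=O)O[C@@](C)(CC[C@@H]2O)[C@@H]13 | intermediate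
16 | core acetic ester, methyl [(1R,3aS,4S,7S,7aS)-4-(tert-butyldimethylsilyloxy)-7-methylhydrindan-1-yl]acetate 3a-carboxylic acid 7-lactone | COC(=O)C[C@H]1CC[C@@]23C(=O)O[C@@](C)(CC[C@@H]2O[Si](C)(C)C(C)(C)C)[C@@H]13 | intermediate
17 | (S)-pantolactone | CC1(C)COC(=O)[C@H]1O | starting material
18 | (S)-3-(tert-butyldimethylsilyloxy)-4,4-dimethyldihydrofuran-2(3H)-one | CC1(C)COC(=O)[C@H]1O[Si](C)(C)C(C)(C)C | intermediate
19 | (3S)-3-(tert-butyldimethylsilyloxy)-4,4-dimethyltetrahydrofuran-2-ol, anomeric mixture | CC1(C)COC(O)[C@H]1O[Si](C)(C)C(C)(C)C | intermediate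
20 | (R)-3-(tert-butyldimethylsilyloxy)-2,2-dimethylpent-4-en-1-ol | C=C[C@@H](O[Si](C)(C)C(C)(C)C)C(C)(C)CO | intermediate
21 | B-alkyl-9-borabicyclo[3.3.1]nonane adduct of 20 | OCC(C)(C)[C@H](O[Si](C)(C)C(C)(C)C)CCB1C2CCCC1CCC2 | intermediate
22 | (R)-3-(tert-butyldimethylsilyloxy)-2,2-dimethylpentane-1,5-diol | OCC[C@@H](O[Si](C)(C)C(C)(C)C)C(C)(C)CO | intermediate
23 | (R)-1,5-dibromo-3-(tert-butyldimethylsilyloxy)-2,2-dimethylpentane | BrCC[C@@H](O[Si](C)(C)C(C)(C)C)C(C)(C)CBr | intermediate
24 | (R)-[3-(tert-butyldimethylsilyloxy)-2,2-dimethylpentane-1,5-diyl]bis(magnesium bromide) | Br[Mg]CC[C@@H](O[Si](C)(C)C(C)(C)C)C(C)(C)C[Mg]Br | intermediate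
25 | keto-Grignard intermediate (ketone at C1′, neopentyl C–MgBr at C2′) | Br[Mg]CC(C)(C)[C@H](O[Si](C)(C)C(C)(C)C)CCC(=O)C[C@H]1CC[C@@]23C(=O)O[C@@](C)(CC[C@@H]2O[Si](C)(C)C(C)(C)C)[C@@H]13 | intermediate
26 | side-ring tertiary alcohol bis-silyl ether (1′R,4′R; core 1R,3aS,4S,7S,7aS) | O[C@@]1(C[C@H]2CC[C@@]34C(=O)O[C@@](C)(CC[C@@H]3O[Si](C)(C)C(C)(C)C)[C@@H]24)CC[C@@H](O[Si](C)(C)C(C)(C)C)C(C)(C)C1 | intermediate
27 | tertiary acetate bis-silyl ether | CC(=O)O[C@@]1(C[C@H]2CC[C@@]34C(=O)O[C@@](C)(CC[C@@H]3O[Si](C)(C)C(C)(C)C)[C@@H]24)CC[C@@H](O[Si](C)(C)C(C)(C)C)C(C)(C)C1 | intermediate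
28 | acetate diol (C4 axial OH, C4′ equatorial OH) | CC(=O)O[C@@]1(C[C@H]2CC[C@@]34C(=O)O[C@@](C)(CC[C@@H]3O)[C@@H]24)CC[C@@H](O)C(C)(C)C1 | intermediate
29 | acetate diketone (C4 and C4′ ketones) | CC(=O)O[C@@]1(C[C@H]2CC[C@@]34C(=O)O[C@@](C)(CCC3=O)[C@@H]24)CCC(=O)C(C)(C)C1 | intermediate
30 | acetate diol with both hydroxyl groups axial (4S,4′S) | CC(=O)O[C@@]1(C[C@H]2CC[C@@]34C(=O)O[C@@](C)(CC[C@@H]3O)[C@@H]24)CC[C@H](O)C(C)(C)C1 | intermediate
31 | CNP0133010.1, (1R,3aR,4R,7S,7aS,1′R,4′R)-dibromo acetate lactone | CC(=O)O[C@@]1(C[C@H]2CC[C@@]34C(=O)O[C@@](C)(CC[C@H]3Br)[C@@H]24)CC[C@@H](Br)C(C)(C)C1 | target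

**Step count**

Total: 21 steps. Longest linear sequence: 15 steps (steps 1–9, then 16–21); the di-Grignard branch is 6 steps (10–15).

**Steps most likely to fail**

1. Step 16. What may go wrong: attack of a C–Mg terminus on the strained lactone carbonyl, a second intermolecular addition to ketone 25 before the ring closes, and incomplete facial control in the ring-closing chair. Fallback, from 16 and 24 and back at 26: the side ring is made first and joined to the core by one C–C bond. The methyl ester of 16 is cleaved selectively (Me3SnOH, 1,2-dichloroethane, 80 °C) to core acetic acid F1, and iododecarboxylation (PhI(OAc)2, I2, hν, cyclohexane) gives core iodomethyl compound F2. Di-Grignard 24 and ethyl formate (THF, 0 °C) give silyloxy dimethylcyclohexanol F3, which Dess–Martin periodinane oxidises to silyloxy dimethylcyclohexanone F4. Samarium Barbier coupling of F2 with F4 (SmI2, HMPA, THF, rt) should give 26: the organosamarium adds along the equatorial trajectory because the axial C3′ methyl blocks the axial one, and the lactone and silyl ethers are inert to SmI2.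

2. Step 21. What may go wrong: anti-periplanar E2 elimination (axial H at C5 and C5′) and 1,2-shift of the axial C3′ methyl or of a C3a ring bond overtaking the slow backside attack at two carbinol carbons that each adjoin a quaternary carbon; reaction at only one centre. Fallback, from 30 and back at 31: the diol is converted (ClCH2SO2Cl, pyridine, 0 °C) into bis(chloromethanesulfonate) F5, a leaving group designed for hindered secondary carbinols, which is displaced with inversion by LiBr (DMF, 50 °C) to give 31.

3. Step 6. What may go wrong: loss of the C7a proton from the C7 cation to give the conjugated dienoate, which erases the ring-fusion centre, or reversible ionisation of the strained lactone under acid. Fallback, from 11 and back at 13: kinetic iodolactonisation (I2, NaHCO3, THF–H2O, 0 °C) gives iodomethyl lactone F6 by anti addition with loss of the auxiliary, and Bu3SnH, AIBN, benzene, 80 °C reduces the C–I bond to give 13.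

Further compounds
F1 | step 16 | core acetic acid, [(1R,3aS,4S,7S,7aS)-4-(tert-butyldimethylsilyloxy)-7-methylhydrindan-1-yl]acetic acid 3a-carboxylic acid 7-lactone | OC(=O)C[C@H]1CC[C@@]23C(=O)O[C@@](C)(CC[C@@H]2O[Si](C)(C)C(C)(C)C)[C@@H]13
F2 | step 16 | core iodomethyl compound (CH2I at C1 in place of CH2CO2Me) | IC[C@H]1CC[C@@]23C(=O)O[C@@](C)(CC[C@@H]2O[Si](C)(C)C(C)(C)C)[C@@H]13
F3 | step 16 | (4R)-4-(tert-butyldimethylsilyloxy)-3,3-dimethylcyclohexan-1-ol, both carbinol epimers | OC1CC[C@@H](O[Si](C)(C)C(C)(C)C)C(C)(C)C1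
F4 | step 16 | (R)-4-(tert-butyldimethylsilyloxy)-3,3-dimethylcyclohexanone | O=C1CC[C@@H](O[Si](C)(C)C(C)(C)C)C(C)(C)C1
F5 | step 21 | bis(chloromethanesulfonate) of diol 30 | CC(=O)O[C@@]1(C[C@H]2CC[C@@]34C(=O)O[C@@](C)(CC[C@@H]3OS(=O)(=O)CCl)[C@@H]24)CC[C@H](OS(=O)(=O)CCl)C(C)(C)C1
F6 | step 6 | iodomethyl lactone (CH2I at C7 in place of CH3 of 13) | COC(=O)/C=C1\CC[C@@]23C(=O)O[C@@](CI)(CCC2=O)[C@@H]13
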